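**Retrosynthetic overview**

1. The last two events are double O-debenzylation and, before it, a chelation-controlled reduction of a side-chain aryl ketone that sets the carbinol carbon (Cα); both are run on the fully coupled ketone.
2. Key disconnection: the bond between tetralin C1 (ring B) and the ring C carbon para to the ether oxygen. It is made by a nickel-catalysed reductive cross-electrophile coupling of a C1 benzylic chloride (both C1 epimers) with an aryl iodide that already carries the complete α-aryloxy ketone side chain; the step sets C1.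
3. Enabling feature: C1 is benzylic to ring A and lies para (through C8a) to the C6 methoxy group, so its C–Cl bond gives a stabilised, planar C1 radical; the neighbouring C2 methyl stereocentre steers the incoming aryl group trans.
4. Tetralin half: C3 by Evans alkylation of a vanillyl bromide, Arndt–Eistert homologation, ring B closed by Friedel–Crafts acylation (C1–C8a), C2 by trans-selective enolate methylation, then C1 ketone to alcohol to chloride.
5. Aryl half: Cβ from ethyl (S)-lactate by Mitsunobu inversion with 4-iodo-2-methoxyphenol (ring C), then Weinreb amide and aryl Grignard (ring D). Only ring B is constructed (step 6); rings A, C and D are bought as arenes.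

Key step: step 13

Remark: locants used below are tetralin C1 (aryl-bearing), C2 and C3 (methyl-bearing), C4 (CH2), ring A (oxygenated benzo ring), ring B (saturated ring), ring C (central benzene ring), ring D (terminal guaiacyl ring), Cα (carbinol carbon) and Cβ (aryloxy-bearing carbon); the five starting materials are assumed to be commercially available.

**Route**

Step 1
Reactants: 1 [4-(benzyloxy)-3-methoxyphenyl]methanol
Product: 2 1-(benzyloxy)-4-(bromomethyl)-2-methoxybenzene
Conditions: PBr3 (0.4 equiv), Et2O, 0 °C; used without storage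
Reagents that add atoms: phosphorus tribromide, BrP(Br)Br
Why: Substitution of an electron-rich benzylic alcohol through its bromophosphite ester is a standard alcohol-to-bromide conversion and should leave the aryl benzyl ether untouched.

Step 2
Reactants: 3 (S)-4-benzyl-3-propanoyl-1,3-oxazolidin-2-one; 2 1-(benzyloxy)-4-(bromomethyl)-2-methoxybenzene
Product: 5 (S)-4-benzyl-3-[(R)-3-(4-(benzyloxy)-3-methoxyphenyl)-2-methylpropanoyl]-1,3-oxazolidin-2-one, via sodium enolate 4 (not isolated)
Conditions: NaN(SiMe3)2 (1.1 equiv), THF, −78 °C; then 2 (1.3 equiv), −78 → −20 °C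
Reagents that add atoms: none
Why: Evans asymmetric alkylation, in which the chelated sodium (Z)-enolate 4 should be alkylated by the benzylic bromide on the face opposite the C4 benzyl group of the auxiliary, setting the methyl-bearing carbon (later tetralin C3) as R.

Step 3
Reactants: 5 (S)-4-benzyl-3-[(R)-3-(4-(benzyloxy)-3-methoxyphenyl)-2-methylpropanoyl]-1,3-oxazolidin-2-one
Product: 7 (R)-3-[4-(benzyloxy)-3-methoxyphenyl]-2-methylpropanoic acid, via peroxy acid 6 (not isolated)
Conditions: LiOH (2 equiv), 30% aq H2O2 (4 equiv), THF–H2O (3:1), 0 °C; then Na2SO3; then HCl to pH 2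
Reagents that add atoms: hydrogen peroxide, OO
Why: Hydroperoxide cleavage of the N-acyl oxazolidinone attacks the exocyclic carbonyl selectively without epimerisation, and sulfite reduces peroxy acid 6 to the carboxylic acid.

Step 4
Reactants: 7 (R)-3-[4-(benzyloxy)-3-methoxyphenyl]-2-methylpropanoic acid
Product: 9 (R)-4-[4-(benzyloxy)-3-methoxyphenyl]-1-diazo-3-methylbutan-2-one, via acid chloride 8 (not isolated)
Conditions: (COCl)2 (1.5 equiv), DMF (cat.), CH2Cl2, 0 °C → rt; evaporate; Me3SiCHN2 (2 equiv), THF–MeCN (1:1), 0 °C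
Reagents that add atoms: trimethylsilyldiazomethane, C[Si](C)(C)C=[N+]=[N-]
Why: First half of the Arndt–Eistert homologation, in which acid chloride 8 (made without base, so the α-stereocentre is not lost through a ketene) acylates the diazomethane reagent to give the α-diazoketone.

Step 5
Reactants: 9 (R)-4-[4-(benzyloxy)-3-methoxyphenyl]-1-diazo-3-methylbutan-2-one
Product: 11 (R)-4-[4-(benzyloxy)-3-methoxyphenyl]-3-methylbutanoic acid, via ketene 10 (not isolated)
Conditions: PhCO2Ag (0.1 equiv), Et3N (3 equiv), THF–H2O (10:1), rt, dark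
Reagents that add atoms: water, O
Why: Silver-catalysed Wolff rearrangement, in which the stereogenic carbon migrates with retention to give ketene 10 and water traps it as the one-carbon-homologated acid.

Step 6
Reactants: 11 (R)-4-[4-(benzyloxy)-3-methoxyphenyl]-3-methylbutanoic acid
Product: 13 (R)-7-(benzyloxy)-6-methoxy-3-methyl-3,4-dihydronaphthalen-1(2H)-one, via mixed trifluoroacetic anhydride 12 (not isolated)
Conditions: (CF3CO)2O (1.5 equiv), CH2Cl2, 0 °C → rt
Reagents that add atoms: none
Why: Intramolecular Friedel–Crafts acylation through mixed anhydride 12 should close six-membered ring B at the unhindered ring position para to the methoxy group (C8a), without touching the C3 stereocentre or, at this temperature, the benzyl ether.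

Step 7
Reactants: 13 (R)-7-(benzyloxy)-6-methoxy-3-methyl-3,4-dihydronaphthalen-1(2H)-one
Product: 15 (2S,3R)-7-(benzyloxy)-6-methoxy-2,3-dimethyl-3,4-dihydronaphthalen-1(2H)-one, via lithium enolate 14 (not isolated)
Conditions: LiN(iPr)2 (1.05 equiv), THF, −78 °C; MeI (1.5 equiv), −78 → −40 °C; if needed NaOMe (cat.), MeOH, rt
Reagents that add atoms: iodomethane, CI
Why: Kinetic enolate alkylation, in which MeI should attack lithium enolate 14 anti to the adjacent C3 methyl group to give the 2,3-trans ketone, which is also the thermodynamically preferred diequatorial epimer, so any cis isomer can be equilibrated with methoxide.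

Step 8
Reactants: 15 (2S,3R)-7-(benzyloxy)-6-methoxy-2,3-dimethyl-3,4-dihydronaphthalen-1(2H)-one
Product: 16 (2S,3R)-7-(benzyloxy)-6-methoxy-2,3-dimethyl-1,2,3,4-tetrahydronaphthalen-1-ol (mixture of C1 epimers)
Conditions: NaBH4 (1.5 equiv), MeOH–THF, 0 °C
Reagents that add atoms: none
Why: Borohydride reduction of the aryl ketone is routine, and the C1 configuration does not matter because both epimers converge on one radical in step 13.

Step 9
Reactants: 16 (2S,3R)-7-(benzyloxy)-6-methoxy-2,3-dimethyl-1,2,3,4-tetrahydronaphthalen-1-ol (mixture of C1 epimers)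
Product: 17 (2S,3R)-7-(benzyloxy)-1-chloro-6-methoxy-2,3-dimethyl-1,2,3,4-tetrahydronaphthalene (mixture of C1 epimers)
Conditions: SOCl2 (1.2 equiv), CH2Cl2, −20 → 0 °C; volatiles removed in vacuo; crude 17 used at once
Reagents that add atoms: thionyl chloride, O=S(Cl)Cl
Why: Chlorination of the methoxy-activated benzylic alcohol through its chlorosulfite with internal return of chloride, run cold and without base, should outpace loss of the C2 proton, so the C2 and C3 stereocentres are kept.

Step 10
Reactants: 18 4-iodo-2-methoxyphenol; 19 ethyl (S)-2-hydroxypropanoate (ethyl L-lactate)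
Product: 20 ethyl (R)-2-(4-iodo-2-methoxyphenoxy)propanoate
Conditions: PPh3 (1.2 equiv), DIAD (1.2 equiv), THF, 0 °C → rt
Reagents that add atoms: none
Why: Mitsunobu etherification of the phenol with the secondary lactate alcohol proceeds by SN2 inversion, turning the (S)-lactate into the (R)-aryloxypropanoate whose stereocentre becomes Cβ.

Step 11
Reactants: 20 ethyl (R)-2-(4-iodo-2-methoxyphenoxy)propanoate
Product: 21 (R)-2-(4-iodo-2-methoxyphenoxy)-N-methoxy-N-methylpropanamide
Conditions: AlMe3 (3 equiv), MeNH(OMe)·HCl (3 equiv), CH2Cl2, 0 °C → rt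
Reagents that add atoms: N,O-dimethylhydroxylamine hydrochloride, CNOC.Cl
Why: Weinreb amide formation by aminolysis of the ester with an aluminium amide is weakly basic, so the α-aryloxy stereocentre should be retained, and it does not touch the aryl iodide.

Step 12
Reactants: 21 (R)-2-(4-iodo-2-methoxyphenoxy)-N-methoxy-N-methylpropanamide; 22 1-(benzyloxy)-4-bromo-2-methoxybenzene
Product: 24 (R)-1-[4-(benzyloxy)-3-methoxyphenyl]-2-(4-iodo-2-methoxyphenoxy)propan-1-one, via arylmagnesium bromide 23 (not isolated)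
Conditions: 22 (1.5 equiv), Mg turnings, I2 (cat.), THF, 50 °C; then 21, THF, 0 °C; aq NH4Cl
Reagents that add atoms: none
Why: Weinreb ketone synthesis, in which Grignard reagent 23 adds once to give a chelated tetrahedral intermediate that releases the ketone only on work-up, while iodine–magnesium exchange between two electron-rich aryl groups is slow at 0 °C.

Step 13
Reactants: 17 (2S,3R)-7-(benzyloxy)-1-chloro-6-methoxy-2,3-dimethyl-1,2,3,4-tetrahydronaphthalene (mixture of C1 epimers); 24 (R)-1-[4-(benzyloxy)-3-methoxyphenyl]-2-(4-iodo-2-methoxyphenoxy)propan-1-one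
Product: 25 (R)-1-[4-(benzyloxy)-3-methoxyphenyl]-2-{4-[(1S,2S,3R)-7-(benzyloxy)-6-methoxy-2,3-dimethyl-1,2,3,4-tetrahydronaphthalen-1-yl]-2-methoxyphenoxy}propan-1-one
Conditions: NiBr2·DME (10 mol %), 4,4'-di-tert-butyl-2,2'-bipyridine (12 mol %), Mn powder (3 equiv), NaI (0.5 equiv), DMA, 25 °C; 17 (1.5 equiv) added as a DMA solution
Reagents that add atoms: none
Why: Zerovalent nickel bearing the bipyridine ligand inserts into the C–I bond of 24, a monovalent nickel species abstracts chlorine from either C1 epimer of 17 to give one planar benzylic radical at C1 (stabilised by ring A and by the C6 methoxy group para to C8a), the arylnickel species captures this radical, and the resulting trivalent nickel species reductively eliminates the C1–aryl bond while Mn returns nickel to its low-valent state. The closest known reaction type is the nickel-catalysed reductive cross-electrophile coupling of secondary benzylic chlorides, open-chain and cyclic, with aryl iodides to give 1,1-diarylalkanes. No ring is closed in this step. The new stereocentre C1 is controlled by the adjacent C2 methyl group: the bulky arylnickel complex should bond to the radical on the face anti to that methyl group, so the aryl group ends up trans to it with all three ring B substituents equatorial (1S). The step needs cross- over homo-coupling selectivity, which the different activation modes of the sp2 C–I bond (two-electron oxidative addition) and the sp3 C–Cl bond (halogen abstraction) and the excess of 17 should secure, and it needs the C2 configuration to survive, which the radical pathway secures because, unlike a C1 cation, the radical does not lose the C2 hydrogen. The aryl ketone, the benzyl ethers and the base-sensitive Cβ stereocentre of 24 should be inert under these neutral conditions, and no free hydroxyl group is present to be alkylated by 17.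

Step 14
Reactants: 25 (R)-1-[4-(benzyloxy)-3-methoxyphenyl]-2-{4-[(1S,2S,3R)-7-(benzyloxy)-6-methoxy-2,3-dimethyl-1,2,3,4-tetrahydronaphthalen-1-yl]-2-methoxyphenoxy}propan-1-one
Product: 26 (1S,2R)-1-[4-(benzyloxy)-3-methoxyphenyl]-2-{4-[(1S,2S,3R)-7-(benzyloxy)-6-methoxy-2,3-dimethyl-1,2,3,4-tetrahydronaphthalen-1-yl]-2-methoxyphenoxy}propan-1-ol
Conditions: Zn(BH4)2 (2 equiv, ethereal stock solution), Et2O, −20 → 0 °C; aq NH4Cl
Reagents that add atoms: none
Why: Chelation-controlled (Cram chelate) hydride reduction, in which zinc bridges the carbonyl oxygen and the Cβ aryloxy oxygen and hydride is delivered past the small Cβ hydrogen, should set Cα as S, erythro to the R-configured Cβ.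

Step 15
Reactants: 26 (1S,2R)-1-[4-(benzyloxy)-3-methoxyphenyl]-2-{4-[(1S,2S,3R)-7-(benzyloxy)-6-methoxy-2,3-dimethyl-1,2,3,4-tetrahydronaphthalen-1-yl]-2-methoxyphenoxy}propan-1-ol
Product: 27 (6R,7S,8S)-8-[4-{[(1S,2R)-1-hydroxy-1-(4-hydroxy-3-methoxyphenyl)propan-2-yl]oxy}-3-methoxyphenyl]-3-methoxy-6,7-dimethyl-5,6,7,8-tetrahydronaphthalen-2-ol (target, CID53359464)
Conditions: H2 (1 atm), 10% Pd/C, EtOAc–MeOH, rt, stopped after uptake of two equivalents
Reagents that add atoms: none
Why: Catalytic hydrogenolysis of the two aryl benzyl ethers under neutral conditions at atmospheric pressure should be faster than hydrogenolysis of the secondary benzylic alcohol or attack on the diarylmethine C1–H bond, and no stereocentre is affected.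

**Compound list**

1 | [4-(benzyloxy)-3-methoxyphenyl]methanol | COc1cc(CO)ccc1OCc1ccccc1 | starting material
2 | 1-(benzyloxy)-4-(bromomethyl)-2-methoxybenzene | COc1cc(CBr)ccc1OCc1ccccc1 | intermediate
3 | (S)-4-benzyl-3-propanoyl-1,3-oxazolidin-2-one | CCC(=O)N1[C@@H](Cc2ccccc2)COC1=O | starting material
4 | sodium (Z)-enolate of 3 | C/C=C(\[O-])N1[C@@H](Cc2ccccc2)COC1=O.[Na+] | intermediate
5 | (S)-4-benzyl-3-[(R)-3-(4-(benzyloxy)-3-methoxyphenyl)-2-methylpropanoyl]-1,3-oxazolidin-2-one | C[C@H](Cc1ccc(OCc2ccccc2)c(OC)c1)C(=O)N1[C@@H](Cc2ccccc2)COC1=O | intermediate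
6 | (R)-3-[4-(benzyloxy)-3-methoxyphenyl]-2-methylpropaneperoxoic acid (present as its lithium salt) | C[C@H](Cc1ccc(OCc2ccccc2)c(OC)c1)C(=O)OO | intermediate
7 | (R)-3-[4-(benzyloxy)-3-methoxyphenyl]-2-methylpropanoic acid | C[C@H](Cc1ccc(OCc2ccccc2)c(OC)c1)C(=O)O | intermediate
8 | (R)-3-[4-(benzyloxy)-3-methoxyphenyl]-2-methylpropanoyl chloride | C[C@H](Cc1ccc(OCc2ccccc2)c(OC)c1)C(Cl)=O | intermediate
9 | (R)-4-[4-(benzyloxy)-3-methoxyphenyl]-1-diazo-3-methylbutan-2-one | C[C@H](Cc1ccc(OCc2ccccc2)c(OC)c1)C(=O)C=[N+]=[N-] | intermediate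
10 | (R)-4-[4-(benzyloxy)-3-methoxyphenyl]-3-methylbut-1-en-1-one (ketene) | C[C@H](Cc1ccc(OCc2ccccc2)c(OC)c1)C=C=O | intermediate
11 | (R)-4-[4-(benzyloxy)-3-methoxyphenyl]-3-methylbutanoic acid | C[C@H](Cc1ccc(OCc2ccccc2)c(OC)c1)CC(=O)O | intermediate
12 | mixed anhydride of 11 with trifluoroacetic acid | C[C@H](Cc1ccc(OCc2ccccc2)c(OC)c1)CC(=O)OC(=O)C(F)(F)F | intermediate
13 | (R)-7-(benzyloxy)-6-methoxy-3-methyl-3,4-dihydronaphthalen-1(2H)-one | C[C@@H]1Cc2cc(OC)c(OCc3ccccc3)cc2C(=O)C1 | intermediate
14 | lithium enolate of 13 (C1–C2 enolate) | C[C@@H]1Cc2cc(OC)c(OCc3ccccc3)cc2C([O-])=C1.[Li+] | intermediate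
15 | (2S,3R)-7-(benzyloxy)-6-methoxy-2,3-dimethyl-3,4-dihydronaphthalen-1(2H)-one (2,3-trans) | O=C1c2cc(OCc3ccccc3)c(OC)cc2C[C@@H](C)[C@@H]1C | intermediate
16 | (2S,3R)-7-(benzyloxy)-6-methoxy-2,3-dimethyl-1,2,3,4-tetrahydronaphthalen-1-ol (mixture of C1 epimers, C1 left undefined) | OC1c2cc(OCc3ccccc3)c(OC)cc2C[C@@H](C)[C@@H]1C | intermediate
17 | (2S,3R)-7-(benzyloxy)-1-chloro-6-methoxy-2,3-dimethyl-1,2,3,4-tetrahydronaphthalene (mixture of C1 epimers, C1 left undefined) | ClC1c2cc(OCc3ccccc3)c(OC)cc2C[C@@H](C)[C@@H]1C | intermediate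
18 | 4-iodo-2-methoxyphenol | COc1cc(I)ccc1O | starting material
19 | ethyl (S)-2-hydroxypropanoate | CCOC(=O)[C@H](C)O | starting material
20 | ethyl (R)-2-(4-iodo-2-methoxyphenoxy)propanoate | CCOC(=O)[C@@H](C)Oc1ccc(I)cc1OC | intermediate
21 | (R)-2-(4-iodo-2-methoxyphenoxy)-N-methoxy-N-methylpropanamide | CON(C)C(=O)[C@@H](C)Oc1ccc(I)cc1OC | intermediate
22 | 1-(benzyloxy)-4-bromo-2-methoxybenzene | COc1cc(Br)ccc1OCc1ccccc1 | starting material
23 | [4-(benzyloxy)-3-methoxyphenyl]magnesium bromide | COc1cc([Mg]Br)ccc1OCc1ccccc1 | intermediate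
24 | (R)-1-[4-(benzyloxy)-3-methoxyphenyl]-2-(4-iodo-2-methoxyphenoxy)propan-1-one | COc1cc(C(=O)[C@@H](C)Oc2ccc(I)cc2OC)ccc1OCc1ccccc1 | intermediate
25 | (R)-1-[4-(benzyloxy)-3-methoxyphenyl]-2-{4-[(1S,2S,3R)-7-(benzyloxy)-6-methoxy-2,3-dimethyl-1,2,3,4-tetrahydronaphthalen-1-yl]-2-methoxyphenoxy}propan-1-one | COc1cc(C(=O)[C@@H](C)Oc2ccc([C@H]3c4cc(OCc5ccccc5)c(OC)cc4C[C@@H](C)[C@@H]3C)cc2OC)ccc1OCc1ccccc1 | intermediate
26 | (1S,2R)-1-[4-(benzyloxy)-3-methoxyphenyl]-2-{4-[(1S,2S,3R)-7-(benzyloxy)-6-methoxy-2,3-dimethyl-1,2,3,4-tetrahydronaphthalen-1-yl]-2-methoxyphenoxy}propan-1-ol (erythro) | COc1cc([C@H](O)[C@@H](C)Oc2ccc([C@H]3c4cc(OCc5ccccc5)c(OC)cc4C[C@@H](C)[C@@H]3C)cc2OC)ccc1OCc1ccccc1 | intermediate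
27 | (6R,7S,8S)-8-[4-{[(1S,2R)-1-hydroxy-1-(4-hydroxy-3-methoxyphenyl)propan-2-yl]oxy}-3-methoxyphenyl]-3-methoxy-6,7-dimethyl-5,6,7,8-tetrahydronaphthalen-2-ol | COc1cc([C@H](O)[C@@H](C)Oc2ccc([C@H]3c4cc(O)c(OC)cc4C[C@@H](C)[C@@H]3C)cc2OC)ccc1O | target

**Step count and risks**

Total step count: 15. Longest linear sequence: 12 steps (steps 1–9, then 13–15); the aryl half takes 3 steps (10–12).

The three steps most likely to fail:

1. Step 13 (together with the labile chloride from step 9). Chloride 17 may ionise and lose the C2 proton, giving the dihydronaphthalene and eroding C2, before the radical is formed. One partner may also homocouple or be hydrodehalogenated, and facial selectivity at C1 may be incomplete. The fallback is a polar, stepwise assembly that sets out from alcohol 16 and returns to the route at 25. Alcohol 16 is treated with an excess of 2-methoxyphenol and catalytic Bi(OTf)3 in CH2Cl2 at −20 °C. This Friedel–Crafts alkylation should occur para to the phenolic hydroxyl group and trans to the C2 methyl group, the excess phenol capturing the cation before proton loss, to give 4-[(1S,2S,3R)-7-(benzyloxy)-6-methoxy-2,3-dimethyl-1,2,3,4-tetrahydronaphthalen-1-yl]-2-methoxyphenol F1. Mitsunobu etherification of this phenol with lactate 19 (PPh3, DIAD, THF) should give ethyl (R)-2-{4-[(1S,2S,3R)-7-(benzyloxy)-6-methoxy-2,3-dimethyl-1,2,3,4-tetrahydronaphthalen-1-yl]-2-methoxyphenoxy}propanoate F2. Aminolysis with AlMe3 and MeNH(OMe)·HCl should give the corresponding N-methoxy-N-methylamide F3, and addition of Grignard reagent 23 should give ketone 25.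

2. Step 14. The weakly basic aryl ether oxygen may not hold the zinc chelate, so hydride delivery may show poor facial selectivity and give an erythro/threo mixture that is hard to separate at this late stage. The fallback sets out from 25 and returns at 26. Non-chelating Felkin–Anh reduction with LiBH(s-Bu)3 in THF at −78 °C should give the threo alcohol (1R,2R)-1-[4-(benzyloxy)-3-methoxyphenyl]-2-{4-[(1S,2S,3R)-7-(benzyloxy)-6-methoxy-2,3-dimethyl-1,2,3,4-tetrahydronaphthalen-1-yl]-2-methoxyphenoxy}propan-1-ol F4. Mitsunobu inversion at Cα with 4-nitrobenzoic acid (PPh3, DIAD, THF, 0 °C) should give the erythro 4-nitrobenzoate of 26, F5. Methanolysis with K2CO3 in MeOH should then release 26.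

3. Step 7. Proton transfer between the product ketone and enolate 14 may lead to double methylation at C2, and the trans selectivity may be incomplete. The fallback sets out from 13 and returns at 15. α-Methylenation of 13 with paraformaldehyde and N-methylanilinium trifluoroacetate in THF at reflux should give (R)-7-(benzyloxy)-6-methoxy-3-methyl-2-methylidene-3,4-dihydronaphthalen-1(2H)-one F6, which cannot be alkylated twice. Hydrogenation of its enone C=C bond with RhCl(PPh3)3 and H2 in benzene, which spares the benzyl ether, followed by equilibration with NaOMe in MeOH, should give the trans ketone 15.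

**Further compounds**

F1 | step 13 | 4-[(1S,2S,3R)-7-(benzyloxy)-6-methoxy-2,3-dimethyl-1,2,3,4-tetrahydronaphthalen-1-yl]-2-methoxyphenol | COc1cc([C@H]2c3cc(OCc4ccccc4)c(OC)cc3C[C@@H](C)[C@@H]2C)ccc1O
F2 | step 13 | ethyl (R)-2-{4-[(1S,2S,3R)-7-(benzyloxy)-6-methoxy-2,3-dimethyl-1,2,3,4-tetrahydronaphthalen-1-yl]-2-methoxyphenoxy}propanoate | CCOC(=O)[C@@H](C)Oc1ccc([C@H]2c3cc(OCc4ccccc4)c(OC)cc3C[C@@H](C)[C@@H]2C)cc1OC
F3 | step 13 | (R)-2-{4-[(1S,2S,3R)-7-(benzyloxy)-6-methoxy-2,3-dimethyl-1,2,3,4-tetrahydronaphthalen-1-yl]-2-methoxyphenoxy}-N-methoxy-N-methylpropanamide | CON(C)C(=O)[C@@H](C)Oc1ccc([C@H]2c3cc(OCc4ccccc4)c(OC)cc3C[C@@H](C)[C@@H]2C)cc1OC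
F4 | step 14 | (1R,2R)-1-[4-(benzyloxy)-3-methoxyphenyl]-2-{4-[(1S,2S,3R)-7-(benzyloxy)-6-methoxy-2,3-dimethyl-1,2,3,4-tetrahydronaphthalen-1-yl]-2-methoxyphenoxy}propan-1-ol (threo) | COc1cc([C@@H](O)[C@@H](C)Oc2ccc([C@H]3c4cc(OCc5ccccc5)c(OC)cc4C[C@@H](C)[C@@H]3C)cc2OC)ccc1OCc1ccccc1
F5 | step 14 | (1S,2R)-1-[4-(benzyloxy)-3-methoxyphenyl]-2-{4-[(1S,2S,3R)-7-(benzyloxy)-6-methoxy-2,3-dimethyl-1,2,3,4-tetrahydronaphthalen-1-yl]-2-methoxyphenoxy}propyl 4-nitrobenzoate (erythro) | COc1cc([C@H](OC(=O)c2ccc(cc2)[N+](=O)[O-])[C@@H](C)Oc2ccc([C@H]3c4cc(OCc5ccccc5)c(OC)cc4C[C@@H](C)[C@@H]3C)cc2OC)ccc1OCc1ccccc1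
F6 | step 7 | (R)-7-(benzyloxy)-6-methoxy-3-methyl-2-methylidene-3,4-dihydronaphthalen-1(2H)-one | C=C1C(=O)c2cc(OCc3ccccc3)c(OC)cc2C[C@H]1C
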